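**Strategy.** Ring B is read as a masked 3-methylcyclohex-2-enone (labdane numbering). C6 is carried as a ketone whose two α-carbons (C5, C7) act as nucleophiles, and C8–C9–C10 as a tetrasubstituted enone (C8 carbonyl, C10 β-carbon). One amine-catalysed Michael addition/aldol condensation of the open-chain enedione 14 then makes C5–C10 (ring A, quaternary C10) and C7–C8 (ring B) and gives the labdadienone 16. The step exploits the C6 oxygen flanked by C5 and C7 and the C8=C9 alkene next to quaternary C10. Hydroxylation of the extended enolate at C7 (alkene shifts to C8=C9), reduction of the 6-ketone from the α face, acylation and desilylation complete the route.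

Key step: step 9

Remark: labdane numbering is used for all ring compounds (ring A = C1–C5 and C10; ring B = C5–C10; C17 = methyl on C8; C20 = methyl on C10; side chain C11–C16); α is the face opposite to the C10 methyl group.
Assumption: 1, 7, 10 and 11 are taken as commercial; 14 is drawn as the Z enone and 15 and 16 as the 9α-H epimers, but neither the enone geometry nor the C9 configuration matters, because C9 becomes sp2 again in step 10.

Step 1
Reactants: 1 (E)-3-methylpent-2-en-4-yn-1-ol
Product: 2 (E)-tert-butyldimethyl[(3-methylpent-2-en-4-yn-1-yl)oxy]silane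
Conditions: TBSCl, imidazole, DMF, 0 °C to rt
Reagents that add atoms: tert-butyldimethylsilyl chloride, CC(C)(C)[Si](C)(C)Cl
Why: Silyl ether formation (imidazole-promoted silylation) masks the primary allylic alcohol (future C15–OH) for the base, palladium and hydride steps that follow; no stereocenter is formed.

Step 2
Reactants: 2 (E)-tert-butyldimethyl[(3-methylpent-2-en-4-yn-1-yl)oxy]silane
Product: 3 (E)-tert-butyldimethyl[(3-methylpenta-2,4-dien-1-yl)oxy]silane
Conditions: H2 (1 atm), Pd/CaCO3 poisoned with Pb(OAc)2, quinoline, hexane, rt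
Reagents that add atoms: none
Why: Semihydrogenation over the poisoned palladium catalyst stops at the alkene, so the terminal alkyne becomes the vinyl group of a 1,3-diene while the E trisubstituted alkene (future C13=C14) is left as it is.

Step 3
Reactants: 3 (E)-tert-butyldimethyl[(3-methylpenta-2,4-dien-1-yl)oxy]silane
Product: 5 (E)-5-(tert-butyldimethylsilyloxy)-3-methylpent-3-en-1-ol, via alkylborane 4 (not isolated)
Conditions: 9-BBN, THF, 0 °C to rt; then NaOH, H2O2, 0 °C
Reagents that add atoms: hydrogen peroxide, OO
Why: Hydroboration–oxidation: the bulky borane adds only to the monosubstituted end of the diene with boron on the terminal carbon (future C11), and oxidation with retention gives the primary alcohol; no stereocenter is formed and the E alkene is kept.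

Step 4
Reactants: 5 (E)-5-(tert-butyldimethylsilyloxy)-3-methylpent-3-en-1-ol
Product: 6 (E)-tert-butyl[(5-iodo-3-methylpent-2-en-1-yl)oxy]dimethylsilane
Conditions: I2, PPh3, imidazole, CH2Cl2, 0 °C
Reagents that add atoms: iodine, II
Why: Appel-type iodination (Ph3P/I2) converts the primary alcohol into the primary iodide by SN2 displacement of the oxyphosphonium group without touching the allylic silyl ether.

Step 5
Reactants: 6 (E)-tert-butyl[(5-iodo-3-methylpent-2-en-1-yl)oxy]dimethylsilane; 7 pentane-2,4-dione
Product: 8 3-[(E)-5-(tert-butyldimethylsilyloxy)-3-methylpent-3-en-1-yl]pentane-2,4-dione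
Conditions: K2CO3, acetone, reflux
Reagents that add atoms: none
Why: C-Alkylation of a 1,3-diketone enolate: the potassium enolate of pentane-2,4-dione displaces the primary iodide (SN2), attaching the side chain to the carbon that becomes C9.

Step 6
Reactants: 8 3-[(E)-5-(tert-butyldimethylsilyloxy)-3-methylpent-3-en-1-yl]pentane-2,4-dione
Product: 9 (Z)-3-[(E)-5-(tert-butyldimethylsilyloxy)-3-methylpent-3-en-1-yl]-4-oxopent-2-en-2-yl trifluoromethanesulfonate
Conditions: NaH, THF, 0 °C; then PhNTf2, 0 °C to rt
Reagents that add atoms: N-phenylbis(trifluoromethanesulfonimide), O=S(=O)(N(c1ccccc1)S(=O)(=O)C(F)(F)F)C(F)(F)F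
Why: O-Sulfonylation of the sodium enolate gives the vinylogous acyl triflate (enol triflate), the chelated U-shaped enolate favouring the Z isomer; the alkene geometry is of no consequence later.

Step 7
Reactants: 10 4-methylpent-3-en-2-one; 11 allyltrimethylsilane
Product: 12 4,4-dimethylhept-6-en-2-one
Conditions: TiCl4, CH2Cl2, −78 °C; then H2O
Reagents that add atoms: none
Why: Hosomi–Sakurai conjugate allylation: the allylsilane attacks the β-carbon of the TiCl4-activated enone and creates the gem-dimethyl quaternary carbon (future C4) with a terminal alkene for the coupling.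

Step 8
Reactants: 12 4,4-dimethylhept-6-en-2-one; 9 (Z)-3-[(E)-5-(tert-butyldimethylsilyloxy)-3-methylpent-3-en-1-yl]-4-oxopent-2-en-2-yl trifluoromethanesulfonate
Product: 14 (3Z)-3-[(E)-5-(tert-butyldimethylsilyloxy)-3-methylpent-3-en-1-yl]-4,8,8-trimethylundec-3-ene-2,10-dione, via alkylborane 13 (not isolated)
Conditions: 12, 9-BBN, THF, 0 °C to rt; then 9, PdCl2(dppf) (5 mol %), AsPh3, K3PO4 (aq.), DMF–THF, rt
Reagents that add atoms: none
Why: B-alkyl Suzuki–Miyaura coupling: 9-BBN hydroborates the terminal alkene much faster than it reduces the ketone, and the primary alkylborane couples with the activated enol triflate with retention of alkene geometry to join C1 to C10.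

Step 9
Reactants: 14 (3Z)-3-[(E)-5-(tert-butyldimethylsilyloxy)-3-methylpent-3-en-1-yl]-4,8,8-trimethylundec-3-ene-2,10-dione
Product: 16 15-(tert-butyldimethylsilyloxy)labda-7,13E-dien-6-one (5α-H; 9α-H; 10β-methyl), via Michael adduct 15 (not isolated)
Conditions: 9-amino-9-deoxy-epi-quinine or 9-amino-9-deoxy-epi-quinidine (20 mol %, whichever pseudo-enantiomer leads to 16), CF3CO2H (40 mol %), toluene, 50 °C; aq. NaHCO3 work-up
Reagents that add atoms: none
Why: Proposed new method: the chiral primary amine should condense with the unconjugated C6 methyl ketone, its more substituted secondary enamine (C5) should add 6-exo-trig to the acid-activated enone carbon C10 (Michael step, C5–C10), and the isomeric C7 enamine should then close onto the C8 ketone with loss of water (aldol condensation, C7–C8). The closest known reaction types are the primary-amine-catalysed asymmetric Robinson annulation and the isophorone-type Michael/aldol condensation of a ketone with a β,β-disubstituted enone; what has not been shown is a tetrasubstituted acyclic enone as acceptor in a double ring closure. Ring A closes in the Michael step (6-exo-trig) and ring B in the aldol step (6-exo-trig onto the C8 carbonyl with the enamine double bond inside the new ring). C10 is set by the catalyst, which differentiates the faces of the C5 enamine and, through the chair-like six-membered transition state, the face of C10 that is attacked; C5 (α to the new enone carbonyl) and C9 (γ) are epimerisable and should settle as the trans-fused 5α-H, 9α-H isomer. The step needs C5 and not C7 as Michael donor, which the ring size secures (six- against eight-membered), and aldolisation C7 to C8 and not C17 to C6, which is secured because the C6 carbonyl hangs on C5 between the quaternary carbons C4 and C10 and is the poorer electrophile.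

Step 10
Reactants: 16 15-(tert-butyldimethylsilyloxy)labda-7,13E-dien-6-one (5α-H; 9α-H; 10β-methyl)
Product: 19 15-(tert-butyldimethylsilyloxy)-7α-(triethylsilyloxy)labda-8,13E-dien-6-one, via potassium dienolate 17 (not isolated), via potassium alkoxide 18 (not isolated)
Conditions: KOt-Bu, THF–t-BuOH, 0 °C; 2-(phenylsulfonyl)-3-phenyloxaziridine, −78 °C; then Et3SiCl, −78 to 0 °C
Reagents that add atoms: 2-(phenylsulfonyl)-3-phenyloxaziridine, O=S(=O)(N1OC1c1ccccc1)c1ccccc1; chlorotriethylsilane, CC[Si](CC)(CC)Cl
Why: Deconjugative α-hydroxylation of an extended enolate by an N-sulfonyloxaziridine: the thermodynamic 6,8-dienolate should take up oxygen at C7 (its α-carbon) from the less hindered α face, anti to the C10 methyl group, which sets the 7α-oxygen while the alkene moves to C8=C9, and the alkoxide is silylated in the same flask.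

Step 11
Reactants: 19 15-(tert-butyldimethylsilyloxy)-7α-(triethylsilyloxy)labda-8,13E-dien-6-one
Product: 20 15-(tert-butyldimethylsilyloxy)-7α-(triethylsilyloxy)labda-8,13E-dien-6β-ol
Conditions: NaBH4, MeOH–THF, −40 to 0 °C
Reagents that add atoms: none
Why: Hydride reduction of a hindered cyclohexanone under steric approach control: the β face of C6 is blocked by the axial methyl groups on C4 and C10, so hydride should enter from the α face and give the axial 6β-alcohol, and the trans-diaxial relation to the 7α-silyl ether prevents silyl migration.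

Step 12
Reactants: 20 15-(tert-butyldimethylsilyloxy)-7α-(triethylsilyloxy)labda-8,13E-dien-6β-ol
Product: 21 15-(tert-butyldimethylsilyloxy)-7α-(triethylsilyloxy)labda-8,13E-dien-6β-yl 3-methylbutanoate
Conditions: 3-methylbutanoyl chloride, DMAP, pyridine, CH2Cl2, 40 °C
Reagents that add atoms: 3-methylbutanoyl chloride, CC(C)CC(Cl)=O
Why: DMAP-catalysed esterification (nucleophilic acyl substitution through the N-acylpyridinium ion) acylates the only free hydroxyl, the hindered axial 6β-OH, without touching a stereocenter.

Step 13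
Reactants: 21 15-(tert-butyldimethylsilyloxy)-7α-(triethylsilyloxy)labda-8,13E-dien-6β-yl 3-methylbutanoate
Product: 22 6β-(3-methylbutanoyloxy)labda-8,13E-diene-7α,15-diol (CNP0173680.1)
Conditions: Bu4NF, AcOH, THF, 0 °C to rt
Reagents that add atoms: none
Why: Fluoride-mediated desilylation frees the 7α- and 15-hydroxyls in one operation, and the trans-diaxial arrangement of the 6β-ester and the 7α-hydroxyl rules out acyl migration.

**Compound list**

1 | (E)-3-methylpent-2-en-4-yn-1-ol | C#C/C(C)=C/CO | starting material
2 | (E)-tert-butyldimethyl[(3-methylpent-2-en-4-yn-1-yl)oxy]silane | C#C/C(C)=C/CO[Si](C)(C)C(C)(C)C | intermediate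
3 | (E)-tert-butyldimethyl[(3-methylpenta-2,4-dien-1-yl)oxy]silane | C=C/C(C)=C/CO[Si](C)(C)C(C)(C)C | intermediate
4 | 9-[(E)-5-(tert-butyldimethylsilyloxy)-3-methylpent-3-en-1-yl]-9-borabicyclo[3.3.1]nonane | C1CCC2CCCC1B2CC/C(C)=C/CO[Si](C)(C)C(C)(C)C | intermediate
5 | (E)-5-(tert-butyldimethylsilyloxy)-3-methylpent-3-en-1-ol | OCC/C(C)=C/CO[Si](C)(C)C(C)(C)C | intermediate
6 | (E)-tert-butyl[(5-iodo-3-methylpent-2-en-1-yl)oxy]dimethylsilane | ICC/C(C)=C/CO[Si](C)(C)C(C)(C)C | intermediate
7 | pentane-2,4-dione | CC(=O)CC(C)=O | starting material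
8 | 3-[(E)-5-(tert-butyldimethylsilyloxy)-3-methylpent-3-en-1-yl]pentane-2,4-dione | CC(=O)C(CC/C(C)=C/CO[Si](C)(C)C(C)(C)C)C(C)=O | intermediate
9 | (Z)-3-[(E)-5-(tert-butyldimethylsilyloxy)-3-methylpent-3-en-1-yl]-4-oxopent-2-en-2-yl trifluoromethanesulfonate | C/C(OS(=O)(=O)C(F)(F)F)=C(\CC/C(C)=C/CO[Si](C)(C)C(C)(C)C)C(C)=O | intermediate
10 | 4-methylpent-3-en-2-one | CC(=O)C=C(C)C | starting material
11 | allyltrimethylsilane | C=CC[Si](C)(C)C | starting material
12 | 4,4-dimethylhept-6-en-2-one | CC(=O)CC(C)(C)CC=C | intermediate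
13 | 7-(9-borabicyclo[3.3.1]nonan-9-yl)-4,4-dimethylheptan-2-one | CC(=O)CC(C)(C)CCCB1C2CCCC1CCC2 | intermediate
14 | (3Z)-3-[(E)-5-(tert-butyldimethylsilyloxy)-3-methylpent-3-en-1-yl]-4,8,8-trimethylundec-3-ene-2,10-dione | C/C(CCCC(C)(C)CC(C)=O)=C(\CC/C(C)=C/CO[Si](C)(C)C(C)(C)C)C(C)=O | intermediate
15 | 15-(tert-butyldimethylsilyloxy)-7,8-secolabd-13E-ene-6,8-dione (Michael adduct; 5α-H, 9α-H, 10β-methyl; acetyl on C5 and the C9 chain on C10 trans on ring A) | CC(=O)[C@H]1C(C)(C)CCC[C@]1(C)[C@@H](CC/C(C)=C/CO[Si](C)(C)C(C)(C)C)C(C)=O | intermediate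
16 | 15-(tert-butyldimethylsilyloxy)labda-7,13E-dien-6-one (5α-H, 9α-H, 10β-methyl; trans-decalin) | CC1=CC(=O)[C@H]2C(C)(C)CCC[C@]2(C)[C@H]1CC/C(C)=C/CO[Si](C)(C)C(C)(C)C | intermediate
17 | potassium 15-(tert-butyldimethylsilyloxy)labda-6,8,13E-trien-6-olate (5α-H, 10β-methyl) | CC1=C(CC/C(C)=C/CO[Si](C)(C)C(C)(C)C)[C@@]2(C)CCCC(C)(C)[C@@H]2C([O-])=C1.[K+] | intermediate
18 | potassium 15-(tert-butyldimethylsilyloxy)-6-oxolabda-8,13E-dien-7α-olate (5α-H, 10β-methyl) | CC1=C(CC/C(C)=C/CO[Si](C)(C)C(C)(C)C)[C@@]2(C)CCCC(C)(C)[C@@H]2C(=O)[C@H]1[O-].[K+] | intermediate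
19 | 15-(tert-butyldimethylsilyloxy)-7α-(triethylsilyloxy)labda-8,13E-dien-6-one (5α-H, 10β-methyl) | CC1=C(CC/C(C)=C/CO[Si](C)(C)C(C)(C)C)[C@@]2(C)CCCC(C)(C)[C@@H]2C(=O)[C@H]1O[Si](CC)(CC)CC | intermediate
20 | 15-(tert-butyldimethylsilyloxy)-7α-(triethylsilyloxy)labda-8,13E-dien-6β-ol (5α-H, 10β-methyl) | CC1=C(CC/C(C)=C/CO[Si](C)(C)C(C)(C)C)[C@@]2(C)CCCC(C)(C)[C@@H]2[C@H](O)[C@H]1O[Si](CC)(CC)CC | intermediate
21 | 15-(tert-butyldimethylsilyloxy)-7α-(triethylsilyloxy)labda-8,13E-dien-6β-yl 3-methylbutanoate (5α-H, 10β-methyl) | CC1=C(CC/C(C)=C/CO[Si](C)(C)C(C)(C)C)[C@@]2(C)CCCC(C)(C)[C@@H]2[C@H](OC(=O)CC(C)C)[C@H]1O[Si](CC)(CC)CC | intermediate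
22 | (5S,6S,7S,10S)-6β-(3-methylbutanoyloxy)labda-8,13E-diene-7α,15-diol, CNP0173680.1 | CC1=C(CC/C(C)=C/CO)[C@@]2(C)CCCC(C)(C)[C@@H]2[C@H](OC(=O)CC(C)C)[C@H]1O | target

**Step count and risks**

Total step count: 13. Longest linear sequence: 12 steps (steps 1 to 6 and 8 to 13).

Step 9 (carries the label). What may go wrong is a Michael step that is too slow or unselective: the enamine may fail to attack the hindered tetrasubstituted enone, or it may attack without face discrimination. As for the sense of induction, one calibration run settles which pseudo-enantiomer of the catalyst is used. The fallback uses known chemistry, sets out from 14 and returns at 16. The base-mediated isophorone-type annulation (KOt-Bu, t-BuOH, 60 °C) closes both rings under thermodynamic control without a chiral agent. It should give 16 as a racemate together with its mirror image, the ent-enone F1. The two are separated by preparative chromatography on a chiral stationary phase (amylose tris(3,5-dimethylphenylcarbamate)), and 16 goes on.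

Step 10. What may go wrong is loss of site control: proton abstraction at C5 or at the C8 methyl group instead of C9, or oxygen transfer to the γ-carbon (C9) of the dienolate. The fallback sets out from 16 and returns at 19. Soft enolisation with Et3SiOTf and Et3N (CH2Cl2, 0 °C) gives the through-conjugated 6-triethylsilyloxy-6,8-diene F2. Rubottom oxidation with dimethyldioxirane (acetone, −78 °C) then epoxidises the enol-ether double bond from the α face; ring opening with 1,4-shift of the silyl group to the new oxygen should deliver 19 directly.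

Step 11. What may go wrong is poor facial selectivity: the axial 7α-silyloxy group favours, on stereoelectronic grounds, hydride attack anti to the C7–O bond, that is from the β face, against the steric bias. The fallback sets out from 16 and returns at 20. The hydroxylation of step 10 is quenched with AcOH instead of Et3SiCl to give the free 7α-hydroxy ketone F3. Me4NBH(OAc)3 (MeCN–AcOH, −30 °C) binds to the 7α-hydroxyl and delivers hydride intramolecularly to the α face of C6, which should give the 6β,7α-diol F4. Et3SiCl and imidazole (DMF, −20 °C) then silylate only the less hindered allylic 7α-hydroxyl and give 20.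

Further compounds
F1 | step 9 | ent-15-(tert-butyldimethylsilyloxy)labda-7,13E-dien-6-one (mirror image of 16) | CC1=CC(=O)[C@@H]2C(C)(C)CCC[C@@]2(C)[C@@H]1CC/C(C)=C/CO[Si](C)(C)C(C)(C)C
F2 | step 10 | 15-(tert-butyldimethylsilyloxy)-6-(triethylsilyloxy)labda-6,8,13E-triene (5α-H, 10β-methyl) | CC1=C(CC/C(C)=C/CO[Si](C)(C)C(C)(C)C)[C@@]2(C)CCCC(C)(C)[C@@H]2C(O[Si](CC)(CC)CC)=C1
F3 | step 11 | 15-(tert-butyldimethylsilyloxy)-7α-hydroxylabda-8,13E-dien-6-one (5α-H, 10β-methyl) | CC1=C(CC/C(C)=C/CO[Si](C)(C)C(C)(C)C)[C@@]2(C)CCCC(C)(C)[C@@H]2C(=O)[C@H]1O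
F4 | step 11 | 15-(tert-butyldimethylsilyloxy)labda-8,13E-diene-6β,7α-diol (5α-H, 10β-methyl) | CC1=C(CC/C(C)=C/CO[Si](C)(C)C(C)(C)C)[C@@]2(C)CCCC(C)(C)[C@@H]2[C@H](O)[C@H]1O
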